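**Plan**

1. Cuts: the C6–C3 bond to indole A (the 2,3-disubstituted indole), the CH2–C3 bond to indole B (the 3-substituted indole), and, in the lactone ring (O1, carbonyl C2, carbinol C3, C4, C5; C6 is the exocyclic CH2), the O1–C5 and C2–C3 bonds.
2. Enabling feature: C2 is 1,2 to the hydroxyl-bearing C3, and its ring oxygen O1 ends 1,3 to C3 on C5. The C2(=O1) unit can therefore ride on the C3 oxygen as the carbamoyl group of a but-3-enyl carbamate, move from O to C3 after α-lithiation (polarity reversal at C3), and then close the five-membered ring through its carbonyl oxygen on C5 of the C5=C6 alkene.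
3. Forward order: but-3-en-1-ol → carbamate → one-pot lithiation / 1,2-carbamoyl shift / iodolactonization (lactone ring, both stereocentres) → epoxy ester → union with the separately made 2,3'-bis-indole and re-lactonization.
4. Stereochemistry: C3 comes from (−)-sparteine-controlled deprotonation, with retention in the shift. C5 comes from 1,3-induction (A(1,3) strain, 3,5-trans) in the amide iodocyclization. Neither centre is touched afterwards.

Key step: step 2

Remark: (−)-sparteine is taken as commercially available; O1, C2–C6 and indoles A and B are used as defined in the plan.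

**Route**

Step 1
Reactants: 1 but-3-en-1-ol; 2 N,N-diisopropylcarbamoyl chloride
Product: 3 but-3-en-1-yl N,N-diisopropylcarbamate
Conditions: NaH, THF, 0 °C; then 2, reflux
Reagents that add atoms: none
Why: O-carbamoylation of the sodium alkoxide (nucleophilic acyl substitution) should install the hindered carbamate that later directs α-lithiation and carries C2 and O1; no stereocentre is formed.

Step 2
Reactants: 3 but-3-en-1-yl N,N-diisopropylcarbamate
Product: 7 (3R,5S)-3-hydroxy-5-(iodomethyl)oxolan-2-one, via α-lithiated carbamate 4 (not isolated), via lithium alkoxide of hydroxy amide 5 (not isolated), via iminium lactone iodide 6 (not isolated)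
Conditions: sBuLi, (−)-sparteine, Et2O, −78 °C; warm to rt; then I2, THF/H2O, rt
Reagents that add atoms: iodine, [I][I]; water, O
Why: sBuLi/(−)-sparteine should remove the pro-S hydrogen next to the carbamate oxygen (sparteine-mediated asymmetric α-lithiation of an O-alkyl carbamate, favoured over the allylic C4–H by pre-complexation to the carbonyl), giving the configurationally stable (S)-lithio species 4. On warming, the carbanion should add to its own carbamate carbonyl and the three-membered alkoxide should open (anionic 1,2-carbamoyl O-to-C shift, the carbamate counterpart of the 1,2-Wittig-type acyl shift of α-lithioalkyl esters), which forms the C2–C3 bond with retention and frees the C3 oxygen as the alkoxide of amide 5. Iodine in wet THF should then activate the terminal C5=C6 alkene, and the amide carbonyl oxygen (O1, already bonded to C2) should attack C5 in a 5-exo-trig closure (iodolactonization of an N,N-dialkyl pent-4-enamide) to give iminium 6, which water hydrolyses to lactone 7 with loss of diisopropylamine. C3 is set by the chiral diamine; C5 is set by 1,3-induction, because A(1,3) strain with the N-isopropyl group holds C3–H in the iminium plane, so the C3 oxygen sits pseudoaxial and the CH2I group pseudoequatorial (3,5-trans). The step needs O- and not N-cyclization and 5-exo and not 6-endo attack, which the tertiary amide (no N–H) and the monosubstituted alkene secure; attack by the free C3 hydroxyl would be 4-exo or 5-endo and should be slow.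

Step 3
Reactants: 7 (3R,5S)-3-hydroxy-5-(iodomethyl)oxolan-2-one
Product: 8 methyl (2R)-2-hydroxy-3-[(2S)-oxiran-2-yl]propanoate
Conditions: K2CO3, MeOH, 0 °C
Reagents that add atoms: methanol, CO
Why: Methanolysis of the lactone should free the C5 alkoxide, which displaces iodide from C6 (3-exo-tet Williamson-type epoxide closure); the O1–C5 bond and both stereocentres are untouched, and the mild carbonate base should not epimerize C3.

Step 4
Reactants: 9 1-methyl-1H-indole-2-carbaldehyde; 10 1-methyl-1H-indole
Product: 11 1-methyl-2-[(1-methyl-1H-indol-3-yl)methyl]-1H-indole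
Conditions: Et3SiH, CF3CO2H, CH2Cl2, 0 °C (10 in excess)
Reagents that add atoms: none
Why: Reductive Friedel–Crafts alkylation: C3 of 10 should add to the protonated aldehyde, the carbinol should ionize to the indole-stabilized cation, and triethylsilane should deliver hydride (ionic hydrogenation) to leave the CH2 bridge; no stereocentre is formed.

Step 5
Reactants: 11 1-methyl-2-[(1-methyl-1H-indol-3-yl)methyl]-1H-indole; 8 methyl (2R)-2-hydroxy-3-[(2S)-oxiran-2-yl]propanoate
Product: 13 chaetoindolone C, via hydroxy ester 12 (not isolated)
Conditions: InBr3 (10 mol%), CH2Cl2, 0 °C to rt (8 in excess); then p-TsOH·H2O (cat.), rt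
Reagents that add atoms: none
Why: Lewis-acid-catalysed Friedel–Crafts alkylation in which C3 of indole A, the most nucleophilic carbon of 11, should open the epoxide at its unhindered terminal carbon C6, followed by acid-catalysed lactonization of the γ-hydroxy ester through O1; C3 and C5 take no part, so the (3R,5R) trans configuration is carried into the target.

**Compound list**

1 | but-3-en-1-ol | C=CCCO | starting material
2 | N,N-diisopropylcarbamoyl chloride | CC(C)N(C(C)C)C(=O)Cl | starting material
3 | but-3-en-1-yl N,N-diisopropylcarbamate | C=CCCOC(=O)N(C(C)C)C(C)C | intermediate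
4 | (S)-1-lithiobut-3-en-1-yl N,N-diisopropylcarbamate (sparteine complex) | C=CC[C@@H](OC(=O)N(C(C)C)C(C)C)[Li] | intermediate
5 | lithium (2R)-1-(diisopropylamino)-1-oxopent-4-en-2-olate | C=CC[C@@H]([O-])C(=O)N(C(C)C)C(C)C.[Li+] | intermediate
6 | N-[(3R,5S)-3-hydroxy-5-(iodomethyl)oxolan-2-ylidene]-N-(propan-2-yl)propan-2-aminium iodide | IC[C@@H]1C[C@@H](O)C(=[N+](C(C)C)C(C)C)O1.[I-] | intermediate
7 | (3R,5S)-3-hydroxy-5-(iodomethyl)oxolan-2-one (3,5-trans) | IC[C@@H]1C[C@@H](O)C(=O)O1 | intermediate
8 | methyl (2R)-2-hydroxy-3-[(2S)-oxiran-2-yl]propanoate | COC(=O)[C@H](O)C[C@H]1CO1 | intermediate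
9 | 1-methyl-1H-indole-2-carbaldehyde | Cn1c(C=O)cc2ccccc21 | starting material
10 | 1-methyl-1H-indole | Cn1ccc2ccccc21 | starting material
11 | 1-methyl-2-[(1-methyl-1H-indol-3-yl)methyl]-1H-indole | Cn1cc(Cc2cc3ccccc3n2C)c2ccccc21 | intermediate
12 | methyl (2R,4R)-2,4-dihydroxy-5-{1-methyl-2-[(1-methyl-1H-indol-3-yl)methyl]-1H-indol-3-yl}pentanoate | COC(=O)[C@H](O)C[C@H](O)Cc1c(Cc2cn(C)c3ccccc23)n(C)c2ccccc12 | intermediate
13 | chaetoindolone C, (3R,5R)-3-hydroxy-5-({1-methyl-2-[(1-methyl-1H-indol-3-yl)methyl]-1H-indol-3-yl}methyl)oxolan-2-one | Cn1cc(Cc2c(C[C@@H]3C[C@@H](O)C(=O)O3)c3ccccc3n2C)c2ccccc21 | target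

**Count and risks**

Total step count: 5. Longest linear sequence: 4 steps (1 → 2 → 3 → 5).

Steps most likely to fail:

1. Step 2. The thermal 1,2-carbamoyl shift of the lithiated carbamate may be slow, or the carbanion may lose configuration or decompose as a carbenoid while it is warmed. The fallback runs from 1 to 7 and forms the C2–C3 bond by carboxylation at −78 °C. Compound 1 is converted with NaH and 2,2,4,4-tetramethyl-1,3-oxazolidine-3-carbonyl chloride into but-3-en-1-yl 2,2,4,4-tetramethyl-1,3-oxazolidine-3-carboxylate F1. sBuLi/(−)-sparteine at −78 °C followed by CO2 should give (R)-2-[(2,2,4,4-tetramethyl-1,3-oxazolidine-3-carbonyl)oxy]pent-4-enoic acid F2 with retention. MeSO3H in MeOH, then Ba(OH)2 and acidification, should remove the acid-labile carbamate to give (R)-2-hydroxypent-4-enoic acid F3. EDC·HCl/HOBt with Me2NH should give (R)-2-hydroxy-N,N-dimethylpent-4-enamide F4, whose iodolactonization (I2, THF/H2O) returns to 7.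

2. Step 5. Intermolecular opening of the unactivated aliphatic epoxide by the indole may be sluggish, and intramolecular opening by the ester carbonyl may compete. The fallback runs from 11 and 7 to 13 and bypasses 8. NBS in THF at −78 °C should brominate C3 of indole A of 11 to give 3-bromo-1-methyl-2-[(1-methyl-1H-indol-3-yl)methyl]-1H-indole F5. This is joined to iodide 7 by nickel-catalysed reductive cross-electrophile coupling (NiI2, 4,4'-di-tert-butyl-2,2'-bipyridine, Mn powder, NaI, DMPU, 60 °C). Manganese is chosen over zinc to avoid reductive opening of the β-acyloxy iodide.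

3. Step 4. Product 11 may be alkylated further by protonated 9, a tris(indolyl)methane may form, or an indole may be over-reduced to the indoline by silane and acid. The fallback runs from 9 to 11 and separates reduction from C–C bond formation. NaBH4 in MeOH should reduce 9 to (1-methyl-1H-indol-2-yl)methanol F6, which is added slowly to an excess of 10 with Sc(OTf)3 (5 mol%) in CH2Cl2 (Friedel–Crafts alkylation at C3 of 10) to give 11.

**Further compounds**

F1 | step 2 | but-3-en-1-yl 2,2,4,4-tetramethyl-1,3-oxazolidine-3-carboxylate | C=CCCOC(=O)N1C(C)(C)COC1(C)C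
F2 | step 2 | (R)-2-[(2,2,4,4-tetramethyl-1,3-oxazolidine-3-carbonyl)oxy]pent-4-enoic acid | C=CC[C@@H](OC(=O)N1C(C)(C)COC1(C)C)C(O)=O
F3 | step 2 | (R)-2-hydroxypent-4-enoic acid | C=CC[C@@H](O)C(O)=O
F4 | step 2 | (R)-2-hydroxy-N,N-dimethylpent-4-enamide | C=CC[C@@H](O)C(=O)N(C)C
F5 | step 5 | 3-bromo-1-methyl-2-[(1-methyl-1H-indol-3-yl)methyl]-1H-indole | Cn1cc(Cc2c(Br)c3ccccc3n2C)c2ccccc21
F6 | step 4 | (1-methyl-1H-indol-2-yl)methanol | Cn1c(CO)cc2ccccc21
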